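Everything rests on one reading of the target: the ester carbon C1, the methylene C2 and the dioxane carbons C3–C6 are six carbons in a row, oxygenated at both ends (C1 and C6) and already spanned by the O1–O2 bridge of the 1,2-dioxane ring, so the molecule is a peroxide-bridged cyclohexanone whose C1–C6 bond has been cut by oxygen insertion. A catalyst-controlled Baeyer–Villiger oxidation of a racemic 2,3-dioxabicyclo[2.2.2]octan-5-one, whose bridgehead next to the carbonyl carries the silylated pentynyl chain, should in one operation create the C6–O ketal bond with retention, expand the carbocycle to a bridged seven-membered lactone and pick out the (3S) enantiomer.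

Key step: step 5

Remark on numbering and stereochemistry: atom numbers are those of the target (C1 ester carbonyl, C2 its methylene, C3–C6 ring carbons, O2 on C3, O1 on C6). The target is (3S,6R), with OMe on C6 cis to the C3 side arm (OMe axial, both carbon substituents equatorial). Compounds 5, 8 and 9 are racemates, and the SMILES of 8 and 9 show the enantiomer that is carried on.

Remark on design: the enol oxygen carries TBS and the alkyne TMS, so the ketone can be released with acidic fluoride without base and without loss of the alkynyl silane. The oxidation is run without any basic buffer, because the β-peroxy ketone opens by elimination under base.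

Assumption: which antipode of the N,N′-dioxide ligand makes the (1S,4R) ketone the fast-reacting enantiomer is settled by a short screen; both antipodes are accessible from L- or D-pipecolic acid.

Step 1
Reactants: 1 (5-chloropent-1-yn-1-yl)trimethylsilane
Product: 2 (5-iodopent-1-yn-1-yl)trimethylsilane
Conditions: NaI, acetone, reflux
Reagents that add atoms: sodium iodide, [Na+].[I-]
Why: Finkelstein halide exchange, an SN2 displacement of the primary chloride by iodide that is driven by precipitation of NaCl; no stereocentre is involved.

Step 2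
Reactants: 3 cyclohex-2-en-1-one; 2 (5-iodopent-1-yn-1-yl)trimethylsilane
Product: 5 6-[5-(trimethylsilyl)pent-4-yn-1-yl]cyclohex-2-en-1-one (racemate), via lithium cyclohexadienolate 4 (not isolated)
Conditions: LiN(iPr)2, THF, −78 °C (3 added slowly); then 2, DMPU, −78 → −20 °C
Reagents that add atoms: none
Why: Kinetic deprotonation of the enone takes the saturated α′ carbon, and the cross-conjugated lithium dienolate is C-alkylated by the primary iodide (SN2 enolate alkylation); the new stereocentre forms as a racemate and is erased in step 3.

Step 3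
Reactants: 5 6-[5-(trimethylsilyl)pent-4-yn-1-yl]cyclohex-2-en-1-one
Product: 7 tert-butyldimethyl({2-[5-(trimethylsilyl)pent-4-yn-1-yl]cyclohexa-1,5-dien-1-yl}oxy)silane, via substituted lithium dienolate 6 (not isolated)
Conditions: LiN(iPr)2, THF, −78 °C; TBSCl, DMPU, −78 °C → rt; filtration through Et3N-deactivated silica
Reagents that add atoms: tert-butyldimethylsilyl chloride, CC(C)(C)[Si](C)(C)Cl
Why: Kinetic α′-deprotonation again gives the cross-conjugated dienolate, and O-silylation (silyl enol ether formation) should deliver the 2-silyloxy-1,3-diene locked s-cis in the ring; the α′ carbon becomes sp2, so no stereocentre remains.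

Step 4
Reactants: 7 tert-butyldimethyl({2-[5-(trimethylsilyl)pent-4-yn-1-yl]cyclohexa-1,5-dien-1-yl}oxy)silane
Product: 9 (1S,4R)-4-[5-(trimethylsilyl)pent-4-yn-1-yl]-2,3-dioxabicyclo[2.2.2]octan-5-one as the racemate, via bicyclic silyl enol ether endoperoxide 8 (not isolated)
Conditions: O2, 5,10,15,20-tetraphenylporphyrin (cat.), visible light, CH2Cl2, −78 °C; then HF·pyridine, THF, −40 → 0 °C; pH 7 phosphate work-up
Reagents that add atoms: oxygen, O=O
Why: [4+2] cycloaddition of singlet oxygen across the termini of the s-cis diene gives the endoperoxide with both bridgehead C–O bonds necessarily cis (racemic, the diene being achiral), and acidic fluoride then cleaves the enol O–Si bond to release the ketone while the alkynyl C–Si bond and the base-sensitive β-peroxy ketone are spared.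

Step 5
Reactants: 9 (1S,4R)-4-[5-(trimethylsilyl)pent-4-yn-1-yl]-2,3-dioxabicyclo[2.2.2]octan-5-one as the racemate
Product: 11 (1R,5S)-1-[5-(trimethylsilyl)pent-4-yn-1-yl]-2,6,7-trioxabicyclo[3.2.2]nonan-3-one, via Criegee adduct 10 (not isolated)
Conditions: Sc(OTf)3 (10 mol %), chiral N,N′-dioxide ligand (two N-oxidised pipecolic acid 2,6-diisopropylanilide units joined through nitrogen by a 1,3-propylene tether, 10 mol %), mCPBA (0.55 equiv), EtOAc, −20 °C, no base; stopped near half conversion; the unoxidised mirror-image half of 9 is removed by chromatography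
Reagents that add atoms: 3-chloroperoxybenzoic acid (mCPBA), O=C(OO)c1cccc(Cl)c1
Why: Proposed new method: the peracid, activated and positioned by the chiral scandium complex, adds to the ketone carbon (C1 of the target) to give Criegee adduct 10, whose quaternary bridgehead carbon (C6 of the target) shifts from carbon to oxygen as 3-chlorobenzoate leaves; the closest known reaction type is the Baeyer–Villiger oxidation of bridged bicyclic ketones with bridgehead migration, together with its Sc(OTf)3/N,N′-dioxide-catalysed kinetic resolution of racemic 2-substituted cyclohexanones. The seven-membered lactone ring is closed by ring expansion and not by a cyclisation event: the 1,2-shift inserts oxygen into the C1–C6 bond of the six-membered carbocycle while the 1,2-dioxane ring stays intact. The acyloxy ketal centre C6 is formed with retention because the migrating carbon keeps its configuration, so the new C6–O bond is cis to the C2 arm on C3, and its absolute sense is set by the catalyst, which should oxidise only the (1S,4R) half of the racemate when the reaction is stopped near half conversion. Regioselectivity (bridgehead against the C2 methylene) is needed and is secured by the higher migratory aptitude of a fully substituted carbon that bears a lone-pair-donating peroxide oxygen. Chemoselectivity is needed as well and should hold because the peroxide bridge and the silyl alkyne are inert to peracid at −20 °C and because the base-free medium gives the β-peroxy ketone no chance to open by elimination.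

Step 6
Reactants: 11 (1R,5S)-1-[5-(trimethylsilyl)pent-4-yn-1-yl]-2,6,7-trioxabicyclo[3.2.2]nonan-3-one
Product: 13 methyl 2-{(3S,6R)-6-methoxy-6-[5-(trimethylsilyl)pent-4-yn-1-yl]-1,2-dioxan-3-yl}acetate, via methoxy dioxane carboxylic acid 12 (not isolated)
Conditions: HCl (0.05 M in dry MeOH), 0 °C → rt
Reagents that add atoms: methanol, CO
Why: Acid-catalysed solvolysis of the acyloxy peroxyketal through a peroxycarbenium ion that methanol captures, followed by Fischer esterification of the freed acid; the C6 ketal equilibrates under acid to the isomer with axial OMe (anomeric effect) and equatorial chain, which is OMe cis to the C3 arm as in the target, and C3 is not touched.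

Step 7
Reactants: 13 methyl 2-{(3S,6R)-6-methoxy-6-[5-(trimethylsilyl)pent-4-yn-1-yl]-1,2-dioxan-3-yl}acetate
Product: 14 methyl 2-[(3S,6R)-6-methoxy-6-(pent-4-yn-1-yl)-1,2-dioxan-3-yl]acetate
Conditions: K2CO3 (0.2 equiv), MeOH, 0 °C
Reagents that add atoms: none
Why: Carbonate-catalysed methanolysis of the alkynyl C–Si bond (protodesilylation); the catalytic base is too weak to deprotonate the ester α-carbon at 0 °C, so the dioxane ring and both stereocentres should persist.

Step 8
Reactants: 15 dec-9-en-1-ol
Product: 16 dec-9-enal
Conditions: TEMPO (2,2,6,6-tetramethylpiperidin-1-oxyl, 10 mol %), PhI(OAc)2, CH2Cl2, rt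
Reagents that add atoms: none
Why: Oxoammonium-mediated alcohol oxidation with PhI(OAc)2 as terminal oxidant stops at the aldehyde and leaves the terminal alkene alone.

Step 9
Reactants: 16 dec-9-enal
Product: 17 (1E)-1-iodoundeca-1,10-diene
Conditions: CrCl2, CHI3, THF/1,4-dioxane, 0 °C → rt; any Z isomer removed on AgNO3-impregnated silica
Reagents that add atoms: iodoform, IC(I)I
Why: Takai olefination: the geminal dichromium species formed from iodoform and divalent chromium adds to the aldehyde and eliminates to the E-vinyl iodide, the dioxane cosolvent reinforcing the E preference.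

Step 10
Reactants: 14 methyl 2-[(3S,6R)-6-methoxy-6-(pent-4-yn-1-yl)-1,2-dioxan-3-yl]acetate; 17 (1E)-1-iodoundeca-1,10-diene
Product: 18 methyl 2-{(3S,6R)-6-[(6E)-hexadeca-6,15-dien-4-yn-1-yl]-6-methoxy-1,2-dioxan-3-yl}acetate
Conditions: Pd(PPh3)4 (5 mol %), CuI (10 mol %), Et3N (3 equiv), THF, rt, degassed
Reagents that add atoms: none
Why: Sonogashira coupling: oxidative addition of the vinyl iodide to zerovalent palladium, transmetalation from the copper acetylide and reductive elimination form the C(sp)–C(sp2) bond with retention of the E geometry; dialkyl peroxides and peroxyketals should tolerate these mild room-temperature conditions, and no stereocentre is touched.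

Compound list
1 | (5-chloropent-1-yn-1-yl)trimethylsilane | C[Si](C)(C)C#CCCCCl | starting material
2 | (5-iodopent-1-yn-1-yl)trimethylsilane | C[Si](C)(C)C#CCCCI | intermediate
3 | cyclohex-2-en-1-one | O=C1C=CCCC1 | starting material
4 | lithium cyclohexa-1,5-dien-1-olate (not isolated) | [Li+].[O-]C1=CCCC=C1 | intermediate
5 | 6-[5-(trimethylsilyl)pent-4-yn-1-yl]cyclohex-2-en-1-one (racemate) | O=C1C=CCCC1CCCC#C[Si](C)(C)C | intermediate
6 | lithium 2-[5-(trimethylsilyl)pent-4-yn-1-yl]cyclohexa-1,5-dien-1-olate (not isolated) | [Li+].[O-]C1=C(CCCC#C[Si](C)(C)C)CCC=C1 | intermediate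
7 | tert-butyldimethyl({2-[5-(trimethylsilyl)pent-4-yn-1-yl]cyclohexa-1,5-dien-1-yl}oxy)silane | CC(C)(C)[Si](C)(C)OC1=C(CCCC#C[Si](C)(C)C)CCC=C1 | intermediate
8 | tert-butyldimethyl({1-[5-(trimethylsilyl)pent-4-yn-1-yl]-2,3-dioxabicyclo[2.2.2]oct-5-en-6-yl}oxy)silane (racemate, one enantiomer drawn, not isolated) | C[Si](C)(C)C#CCCC[C@@]12CC[C@@H](C=C1O[Si](C)(C)C(C)(C)C)OO2 | intermediate
9 | (1S,4R)-4-[5-(trimethylsilyl)pent-4-yn-1-yl]-2,3-dioxabicyclo[2.2.2]octan-5-one (used as the racemate, reacting enantiomer drawn) | C[Si](C)(C)C#CCCC[C@@]12CC[C@@H](CC1=O)OO2 | intermediate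
10 | (1S,4R)-5-hydroxy-4-[5-(trimethylsilyl)pent-4-yn-1-yl]-2,3-dioxabicyclo[2.2.2]octan-5-yl 3-chlorobenzenecarboperoxoate (Criegee adduct, not isolated, configuration at C5 open) | C[Si](C)(C)C#CCCC[C@@]12CC[C@@H](CC1(O)OOC(=O)c1cccc(Cl)c1)OO2 | intermediate
11 | (1R,5S)-1-[5-(trimethylsilyl)pent-4-yn-1-yl]-2,6,7-trioxabicyclo[3.2.2]nonan-3-one | C[Si](C)(C)C#CCCC[C@@]12CC[C@@H](CC(=O)O1)OO2 | intermediate
12 | 2-{(3S,6R)-6-methoxy-6-[5-(trimethylsilyl)pent-4-yn-1-yl]-1,2-dioxan-3-yl}acetic acid (not isolated) | C[Si](C)(C)C#CCCC[C@]1(OC)CC[C@@H](CC(=O)O)OO1 | intermediate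
13 | methyl 2-{(3S,6R)-6-methoxy-6-[5-(trimethylsilyl)pent-4-yn-1-yl]-1,2-dioxan-3-yl}acetate | C[Si](C)(C)C#CCCC[C@]1(OC)CC[C@@H](CC(=O)OC)OO1 | intermediate
14 | methyl 2-[(3S,6R)-6-methoxy-6-(pent-4-yn-1-yl)-1,2-dioxan-3-yl]acetate | C#CCCC[C@]1(OC)CC[C@@H](CC(=O)OC)OO1 | intermediate
15 | dec-9-en-1-ol | C=CCCCCCCCCO | starting material
16 | dec-9-enal | C=CCCCCCCCC=O | intermediate
17 | (1E)-1-iodoundeca-1,10-diene | C=CCCCCCCC/C=C/I | intermediate
18 | methyl 2-{(3S,6R)-6-[(6E)-hexadeca-6,15-dien-4-yn-1-yl]-6-methoxy-1,2-dioxan-3-yl}acetate | C=CCCCCCCC/C=C/C#CCCC[C@]1(OC)CC[C@@H](CC(=O)OC)OO1 | target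

Total step count: 10. Longest linear sequence: 8 steps (steps 1–7 and 10; steps 8 and 9 make the vinyl iodide).

Steps most likely to fail

Step 5 (proposed new method). What may go wrong: the catalyst fails to tell the two enantiomeric ketones apart in the migration step, the C2 methylene migrates in place of the bridgehead, or the Lewis acid ionises the acyloxy ketal as it forms. The fallback uses known chemistry, sets out from 5 and returns at 13. Enone 5 is deprotonated as in step 3 to dienolate 6 and hydroxylated with 2-(phenylsulfonyl)-3-phenyloxaziridine to racemic 6-hydroxy-6-[5-(trimethylsilyl)pent-4-yn-1-yl]cyclohex-2-en-1-one F1. Pb(OAc)4 in MeOH/benzene cleaves the ketol between the carbonyl and the carbinol carbon to the keto ester methyl (2Z)-6-oxo-11-(trimethylsilyl)undec-2-en-10-ynoate F2. Urea–hydrogen peroxide with catalytic Sc(OTf)3 in MeOH converts the ketone into the methoxy hydroperoxy ketal F3. Et2NH in CF3CH2OH closes the dioxane by intramolecular conjugate addition of the hydroperoxide to the enoate, and brief HCl in MeOH sets the ketal centre as in step 6, giving the racemic dioxane ester F4. Preparative HPLC on a cellulose tris(3,5-dimethylphenylcarbamate) phase then supplies 13.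

Step 4. What may go wrong: ene-type or silyl-shift oxygenation competes with the cycloaddition, or the peroxide bridge opens by elimination while the enol ether is unmasked. The fallback sets out from 7 and returns at 13, replacing the bicyclic peroxide by an open-chain hydroperoxide. One equivalent of ozone in CH2Cl2/MeOH at −78 °C cleaves the electron-rich enol ether double bond of 7; the carbonyl oxide formed on the carbon that carries the side chain is trapped by methanol, which should give the silyl ester hydroperoxy ketal F5. Aqueous work-up hydrolyses the silyl ester to the hydroperoxy ketal acid F6, and (trimethylsilyl)diazomethane converts it into the methyl ester hydroperoxy ketal F3. From there the ring closure and the enantiomer separation of the preceding fallback lead through the racemic dioxane ester F4 to 13.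

Step 10. What may go wrong: the amine and the copper acetylide fragment the peroxide, phosphine-ligated zerovalent palladium reduces it, or the terminal alkyne dimerises oxidatively. The fallback sets out from 14 and 17 and returns at 18, reversing the polarity of the coupling and avoiding amine, copper and phosphine on the peroxide fragment. Alkyne 14 is brominated with N-bromosuccinimide and catalytic AgNO3 in acetone to the bromoalkyne F7. Vinyl iodide 17 is converted with (Bu3Sn)2 and catalytic Pd(PPh3)4 in THF into the E-vinylstannane F8. Stille coupling of the two with PdCl2(MeCN)2 in DMF at rt should give 18 with the E geometry retained.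

Further compounds
F1 | step 5 | 6-hydroxy-6-[5-(trimethylsilyl)pent-4-yn-1-yl]cyclohex-2-en-1-one (racemate) | O=C1C=CCCC1(O)CCCC#C[Si](C)(C)C
F2 | step 5 | methyl (2Z)-6-oxo-11-(trimethylsilyl)undec-2-en-10-ynoate | COC(=O)/C=C\CCC(=O)CCCC#C[Si](C)(C)C
F3 | step 5 | methyl (2Z)-6-hydroperoxy-6-methoxy-11-(trimethylsilyl)undec-2-en-10-ynoate (racemate) | COC(=O)/C=C\CCC(OC)(OO)CCCC#C[Si](C)(C)C
F4 | step 5 | racemate of 13, methyl 2-{(3S,6R)- and (3R,6S)-6-methoxy-6-[5-(trimethylsilyl)pent-4-yn-1-yl]-1,2-dioxan-3-yl}acetate | C[Si](C)(C)C#CCCC[C@]1(OC)CC[C@@H](CC(=O)OC)OO1.C[Si](C)(C)C#CCCC[C@@]1(OC)CC[C@H](CC(=O)OC)OO1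
F5 | step 4 | tert-butyldimethylsilyl (2Z)-6-hydroperoxy-6-methoxy-11-(trimethylsilyl)undec-2-en-10-ynoate (racemate) | CC(C)(C)[Si](C)(C)OC(=O)/C=C\CCC(OC)(OO)CCCC#C[Si](C)(C)C
F6 | step 4 | (2Z)-6-hydroperoxy-6-methoxy-11-(trimethylsilyl)undec-2-en-10-ynoic acid (racemate) | OC(=O)/C=C\CCC(OC)(OO)CCCC#C[Si](C)(C)C
F7 | step 10 | methyl 2-[(3S,6R)-6-(5-bromopent-4-yn-1-yl)-6-methoxy-1,2-dioxan-3-yl]acetate | BrC#CCCC[C@]1(OC)CC[C@@H](CC(=O)OC)OO1
F8 | step 10 | tributyl[(1E)-undeca-1,10-dien-1-yl]stannane | C=CCCCCCCC/C=C/[Sn](CCCC)(CCCC)CCCC
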